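**Retrosynthetic overview**
- The 3-hydroxyl is added last, by C3 lithiation, borylation and oxidation of the flavone; two MOM ethers are then cleaved.
- Ring C is cut at C4a–C4, C4–C3 and O1–C2. C4 is a lone carbonyl carbon between C4a of ring A and C3, so it is brought in as CO in a palladium-catalysed carbonylative annulation of iodoresorcinol 6 with ring B alkyne 9.
- The feature the plan rests on: cut this way, ring A is a resorcinol with a mirror plane through C4a and C7. Its two hydroxyls become O1 and the 5-OH, and its two prenyl groups become those on C6 and C8, without distinction, so ring A needs no protecting group.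
- Iodoresorcinol 6 comes from methyl 2,4,6-trihydroxybenzoate (double C-prenylation, 4-O-methylation, decarboxylation, iodination). Alkyne 9 comes from isovanillin (MOM protection, Ohira–Bestmann homologation).
- Rings A and B are bought; ring C is the only ring formed (step 7).

Key step: step 7

Remark: the target has no stereocentre and no double bond with a configuration, so nothing stereochemical has to be set.

**Route**

Step 1
Reactants: 1 methyl 2,4,6-trihydroxybenzoate; 2 prenyl bromide (1-bromo-3-methylbut-2-ene)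
Product: 3 methyl 2,4,6-trihydroxy-3,5-bis(3-methylbut-2-enyl)benzoate
Conditions: 2 (2.1 equiv), DBU (2.1 equiv), THF, 0 °C to rt
Reagents that add atoms: none
Why: C-alkylation of the phloroglucinol-type phenoxide by the allylic bromide (SN2 at the primary carbon, so the linear prenyl group results) should occur at the two equivalent free ring carbons, the ester blocking the third; this is the usual C-prenylation of acylphloroglucinols.

Step 2
Reactants: 3 methyl 2,4,6-trihydroxy-3,5-bis(3-methylbut-2-enyl)benzoate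
Product: 4 methyl 2,6-dihydroxy-4-methoxy-3,5-bis(3-methylbut-2-enyl)benzoate
Conditions: Me2SO4 (1.05 equiv), K2CO3, acetone, rt
Reagents that add atoms: dimethyl sulfate, COS(=O)(=O)OC
Why: Williamson O-methylation should take the 4-hydroxyl, which is para to the ester, not hydrogen-bonded and the most acidic, while the 2- and 6-hydroxyls stay tied to the ester; the hard electrophile keeps alkylation on oxygen.

Step 3
Reactants: 4 methyl 2,6-dihydroxy-4-methoxy-3,5-bis(3-methylbut-2-enyl)benzoate
Product: 5 5-methoxy-4,6-bis(3-methylbut-2-enyl)benzene-1,3-diol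
Conditions: KOH, MeOH–H2O, reflux, Ar; then aq. citric acid to pH 5
Reagents that add atoms: none
Why: Saponification followed by decarboxylation of the 2,6-dihydroxybenzoate (ipso protonation of the electron-rich ring, loss of CO2) is the standard removal of a carboxyl blocking group from a resorcinol, and the basic medium spares the prenyl groups.

Step 4
Reactants: 5 5-methoxy-4,6-bis(3-methylbut-2-enyl)benzene-1,3-diol
Product: 6 2-iodo-5-methoxy-4,6-bis(3-methylbut-2-enyl)benzene-1,3-diol
Conditions: I2 (1.0 equiv), NaHCO3, THF–H2O, 0 °C; Na2S2O3 quench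
Reagents that add atoms: iodine, II
Why: Electrophilic aromatic iodination of the resorcinol phenoxide can only occur at the one free ring carbon (ortho to both hydroxyls, para to the methoxyl), and with one equivalent of iodine at 0 °C it should outrun attack on the prenyl double bonds.

Step 5
Reactants: 7 isovanillin (3-hydroxy-4-methoxybenzaldehyde)
Product: 8 4-methoxy-3-(methoxymethoxy)benzaldehyde
Conditions: MOMCl, i-Pr2NEt, CH2Cl2, 0 °C to rt
Reagents that add atoms: chloromethyl methyl ether, COCCl
Why: O-Alkylation of the phenol with chloromethyl methyl ether and an amine base (MOM protection) is routine and leaves the aldehyde untouched.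

Step 6
Reactants: 8 4-methoxy-3-(methoxymethoxy)benzaldehyde
Product: 9 4-ethynyl-1-methoxy-2-(methoxymethoxy)benzene
Conditions: dimethyl (1-diazo-2-oxopropyl)phosphonate, K2CO3, MeOH, rt
Reagents that add atoms: dimethyl (1-diazo-2-oxopropyl)phosphonate, CC(=O)C(=[N+]=[N-])P(=O)(OC)OC
Why: Ohira–Bestmann (Seyferth–Gilbert) homologation turns an aryl aldehyde into the terminal alkyne under mild base that the MOM ether tolerates.

Step 7
Reactants: 6 2-iodo-5-methoxy-4,6-bis(3-methylbut-2-enyl)benzene-1,3-diol; 9 4-ethynyl-1-methoxy-2-(methoxymethoxy)benzene (1.5 equiv); 10 carbon monoxide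
Product: 13 5-hydroxy-7-methoxy-2-[4-methoxy-3-(methoxymethoxy)phenyl]-6,8-bis(3-methylbut-2-enyl)chromen-4-one, via aryl ynone 11 (not isolated), via diethylamino enone 12 (not isolated)
Conditions: PdCl2(PPh3)2 (5 mol %), CO (20 bar), Et2NH, 120 °C, autoclave
Reagents that add atoms: none
Why: PdCl2(PPh3)2 is reduced in the amine to zerovalent palladium, which inserts into the C–I bond of 6; CO inserts to give the aroylpalladium iodide, and alkynyl transfer from 9 (deprotonated by Et2NH) followed by reductive elimination gives ynone 11, forming C4a–C4 and C4–C3. Et2NH then adds to the ynone to give enaminone 12, and one of the two equivalent ortho hydroxyls attacks the amine-bearing carbon and expels Et2NH, a net 6-endo closure of ring C that forms O1–C2. The closest known reaction type is the palladium-catalysed carbonylative annulation of 2-iodophenols with terminal alkynes to flavones. No stereocentre is formed. The step needs carbonylative over direct alkynylation, which CO pressure and the absence of a copper cocatalyst should secure, and 6-endo over 5-exo (aurone) closure, which the secondary amine secures through the enaminone. Because the mirror plane of 6 makes both hydroxyls and both prenyl groups equivalent, only one flavone can form, and the hydroxyl left over is the hydrogen-bonded 5-OH.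

Step 8
Reactants: 13 5-hydroxy-7-methoxy-2-[4-methoxy-3-(methoxymethoxy)phenyl]-6,8-bis(3-methylbut-2-enyl)chromen-4-one
Product: 14 7-methoxy-5-(methoxymethoxy)-2-[4-methoxy-3-(methoxymethoxy)phenyl]-6,8-bis(3-methylbut-2-enyl)chromen-4-one
Conditions: NaH, MOMCl, DMF, 0 °C to rt
Reagents that add atoms: chloromethyl methyl ether, COCCl
Why: Full deprotonation with NaH breaks the hydrogen bond of the 5-hydroxyl to the C4 carbonyl, and the phenoxide should be O-alkylated by MOMCl (MOM protection), removing the only acidic proton before the lithiation.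

Step 9
Reactants: 14 7-methoxy-5-(methoxymethoxy)-2-[4-methoxy-3-(methoxymethoxy)phenyl]-6,8-bis(3-methylbut-2-enyl)chromen-4-one
Product: 17 3-hydroxy-7-methoxy-5-(methoxymethoxy)-2-[4-methoxy-3-(methoxymethoxy)phenyl]-6,8-bis(3-methylbut-2-enyl)chromen-4-one, via 3-lithioflavone 15 (not isolated), via lithium trimethoxyborate 16 (not isolated)
Conditions: LiN(i-Pr)2 (LDA, 1.5 equiv), THF, −78 °C; B(OMe)3, −78 to 0 °C; H2O2 (30 %), aq. NaHCO3, 0 °C to rt
Reagents that add atoms: hydrogen peroxide, OO
Why: The amide base should remove the C3 proton next to the C4 carbonyl (lithium held by the carbonyl oxygen), B(OMe)3 traps the carbanion, and hydroperoxide oxidises the C–B bond by 1,2-shift of C3 from boron to oxygen; this is the known lithiation–borylation–oxidation of flavones to flavonols, and buffered H2O2 without a peracid leaves the prenyl double bonds alone.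

Step 10
Reactants: 17 3-hydroxy-7-methoxy-5-(methoxymethoxy)-2-[4-methoxy-3-(methoxymethoxy)phenyl]-6,8-bis(3-methylbut-2-enyl)chromen-4-one
Product: 18 3,5-dihydroxy-2-(3-hydroxy-4-methoxyphenyl)-7-methoxy-6,8-bis(3-methylbut-2-enyl)chromen-4-one (CNP0261856.0)
Conditions: HCl (3 M aq.), MeOH–THF, 40 °C
Reagents that add atoms: none
Why: Acid-catalysed acetal cleavage removes both MOM ethers (the one peri to the carbonyl first), and dilute acid at mild temperature should not yet add the 5-hydroxyl across the neighbouring prenyl double bond.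

**Compound list**
1 | methyl 2,4,6-trihydroxybenzoate | COC(=O)c1c(O)cc(O)cc1O | starting material
2 | prenyl bromide (1-bromo-3-methylbut-2-ene) | CC(C)=CCBr | starting material
3 | methyl 2,4,6-trihydroxy-3,5-bis(3-methylbut-2-enyl)benzoate | COC(=O)c1c(O)c(CC=C(C)C)c(O)c(CC=C(C)C)c1O | intermediate
4 | methyl 2,6-dihydroxy-4-methoxy-3,5-bis(3-methylbut-2-enyl)benzoate | COC(=O)c1c(O)c(CC=C(C)C)c(OC)c(CC=C(C)C)c1O | intermediate
5 | 5-methoxy-4,6-bis(3-methylbut-2-enyl)benzene-1,3-diol | COc1c(CC=C(C)C)c(O)cc(O)c1CC=C(C)C | intermediate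
6 | 2-iodo-5-methoxy-4,6-bis(3-methylbut-2-enyl)benzene-1,3-diol | COc1c(CC=C(C)C)c(O)c(I)c(O)c1CC=C(C)C | intermediate
7 | isovanillin (3-hydroxy-4-methoxybenzaldehyde) | COc1ccc(C=O)cc1O | starting material
8 | 4-methoxy-3-(methoxymethoxy)benzaldehyde | COCOc1cc(C=O)ccc1OC | intermediate
9 | 4-ethynyl-1-methoxy-2-(methoxymethoxy)benzene | COCOc1cc(C#C)ccc1OC | intermediate
10 | carbon monoxide | [C-]#[O+] | starting material
11 | 1-[2,6-dihydroxy-4-methoxy-3,5-bis(3-methylbut-2-enyl)phenyl]-3-[4-methoxy-3-(methoxymethoxy)phenyl]prop-2-yn-1-one (not isolated) | COCOc1cc(C#CC(=O)c2c(O)c(CC=C(C)C)c(OC)c(CC=C(C)C)c2O)ccc1OC | intermediate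
12 | (E)-3-(diethylamino)-1-[2,6-dihydroxy-4-methoxy-3,5-bis(3-methylbut-2-enyl)phenyl]-3-[4-methoxy-3-(methoxymethoxy)phenyl]prop-2-en-1-one (not isolated; the geometry has no consequence) | CCN(CC)/C(c1ccc(OC)c(OCOC)c1)=C/C(=O)c1c(O)c(CC=C(C)C)c(OC)c(CC=C(C)C)c1O | intermediate
13 | 5-hydroxy-7-methoxy-2-[4-methoxy-3-(methoxymethoxy)phenyl]-6,8-bis(3-methylbut-2-enyl)chromen-4-one | COc1ccc(-c2cc(=O)c3c(O)c(CC=C(C)C)c(OC)c(CC=C(C)C)c3o2)cc1OCOC | intermediate
14 | 7-methoxy-5-(methoxymethoxy)-2-[4-methoxy-3-(methoxymethoxy)phenyl]-6,8-bis(3-methylbut-2-enyl)chromen-4-one | COCOc1cc(-c2cc(=O)c3c(OCOC)c(CC=C(C)C)c(OC)c(CC=C(C)C)c3o2)ccc1OC | intermediate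
15 | 3-lithio derivative of 14 (not isolated) | [Li]c1c(-c2ccc(OC)c(OCOC)c2)oc2c(CC=C(C)C)c(OC)c(CC=C(C)C)c(OCOC)c2c1=O | intermediate
16 | lithium trimethoxyborate of 14 at C3 (not isolated) | [Li+].CO[B-](OC)(OC)c1c(-c2ccc(OC)c(OCOC)c2)oc2c(CC=C(C)C)c(OC)c(CC=C(C)C)c(OCOC)c2c1=O | intermediate
17 | 3-hydroxy-7-methoxy-5-(methoxymethoxy)-2-[4-methoxy-3-(methoxymethoxy)phenyl]-6,8-bis(3-methylbut-2-enyl)chromen-4-one | COCOc1cc(-c2oc3c(CC=C(C)C)c(OC)c(CC=C(C)C)c(OCOC)c3c(=O)c2O)ccc1OC | intermediate
18 | 3,5-dihydroxy-2-(3-hydroxy-4-methoxyphenyl)-7-methoxy-6,8-bis(3-methylbut-2-enyl)chromen-4-one | COc1ccc(-c2oc3c(CC=C(C)C)c(OC)c(CC=C(C)C)c(O)c3c(=O)c2O)cc1O | target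

**Step count**
Total: 10 steps. Longest linear sequence: 8 steps (steps 1, 2, 3, 4, 7, 8, 9, 10); the alkyne branch is steps 5 and 6.

**Steps most likely to fail, with fallbacks**

Step 7. The electron-rich, doubly ortho-substituted arylpalladium may lose iodine reductively before CO is taken up. The aroylpalladium may be captured by Et2NH as the amide. Alkynylation may run without CO, or the ynone may close 5-exo.
The fallback takes C4 from DMF and makes the ynone without palladium. It sets out from 5 and 9 and comes back at 14.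
- Compound 5 with NaH and MOMCl in DMF should give 3-methoxy-1,5-bis(methoxymethoxy)-2,4-bis(3-methylbut-2-enyl)benzene F1.
- Compound 9 with n-BuLi in THF at −78 °C, then DMF and a KH2PO4 quench, should give 3-[4-methoxy-3-(methoxymethoxy)phenyl]prop-2-ynal F2.
- F1 is lithiated with n-BuLi in THF at 0 °C at its only ring hydrogen, between the two MOM ethers, and added to F2 at −78 °C. This should give racemic 1-[4-methoxy-2,6-bis(methoxymethoxy)-3,5-bis(3-methylbut-2-enyl)phenyl]-3-[4-methoxy-3-(methoxymethoxy)phenyl]prop-2-yn-1-ol F3.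
- MnO2 in CH2Cl2 oxidises F3 to 1-[4-methoxy-2,6-bis(methoxymethoxy)-3,5-bis(3-methylbut-2-enyl)phenyl]-3-[4-methoxy-3-(methoxymethoxy)phenyl]prop-2-yn-1-one F4.
- Et2NH in EtOH at rt adds to F4 to give (E)-3-(diethylamino)-1-[4-methoxy-2,6-bis(methoxymethoxy)-3,5-bis(3-methylbut-2-enyl)phenyl]-3-[4-methoxy-3-(methoxymethoxy)phenyl]prop-2-en-1-one F5.
- HCl (3 M) in MeOH at 40 °C removes the three MOM groups from F5 and closes the pyranone with loss of Et2NH, giving 5-hydroxy-2-(3-hydroxy-4-methoxyphenyl)-7-methoxy-6,8-bis(3-methylbut-2-enyl)chromen-4-one F6.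
- NaH and MOMCl (2.5 equiv) in DMF convert F6 into 14.

Step 4. Iodine may attack a prenyl double bond and the neighbouring hydroxyl may close onto it (iodoetherification) instead of the ring being iodinated. The iodide may also be lost again by protonolysis if the medium turns acidic.
The fallback places iodine by directed ortho-lithiation, in which iodine meets only the aryllithium. It sets out from 5 and comes back at 6.
- Compound 5 with NaH and MOMCl in DMF should give 3-methoxy-1,5-bis(methoxymethoxy)-2,4-bis(3-methylbut-2-enyl)benzene F7 (the same ether as F1).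
- n-BuLi in THF at 0 °C, then I2 at −78 °C, should give 2-iodo-5-methoxy-1,3-bis(methoxymethoxy)-4,6-bis(3-methylbut-2-enyl)benzene F8.
- HCl in MeOH at rt frees 6.

Step 1. Alkylation may stop at the monoprenyl stage, go on to geminal dialkylation with loss of aromaticity, or take place on oxygen.
The fallback builds each prenyl group by O-allylation, Claisen rearrangement and cross-metathesis. It sets out from 1 and comes back at 4, so 3 is bypassed.
- Compound 1 with Me2SO4 (1 equiv) and K2CO3 in acetone should give methyl 2,6-dihydroxy-4-methoxybenzoate F9.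
- Allyl bromide and K2CO3 in DMF at 60 °C should give methyl 4-methoxy-2,6-bis(prop-2-enyloxy)benzoate F10.
- Heating in N,N-diethylaniline at 190 °C moves each allyl group to its only free ortho carbon, giving methyl 2,6-dihydroxy-4-methoxy-3,5-bis(prop-2-enyl)benzoate F11.
- Cross-metathesis with 2-methylbut-2-ene and the second-generation Grubbs catalyst RuCl2(=CHPh)(H2IMes)(PCy3) in CH2Cl2 at 40 °C should give 4.

**Further compounds**
F1 | step 7 | 3-methoxy-1,5-bis(methoxymethoxy)-2,4-bis(3-methylbut-2-enyl)benzene | COCOc1cc(OCOC)c(CC=C(C)C)c(OC)c1CC=C(C)C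
F2 | step 7 | 3-[4-methoxy-3-(methoxymethoxy)phenyl]prop-2-ynal | COCOc1cc(C#CC=O)ccc1OC
F3 | step 7 | 1-[4-methoxy-2,6-bis(methoxymethoxy)-3,5-bis(3-methylbut-2-enyl)phenyl]-3-[4-methoxy-3-(methoxymethoxy)phenyl]prop-2-yn-1-ol (racemic) | COCOc1cc(C#CC(O)c2c(OCOC)c(CC=C(C)C)c(OC)c(CC=C(C)C)c2OCOC)ccc1OC
F4 | step 7 | 1-[4-methoxy-2,6-bis(methoxymethoxy)-3,5-bis(3-methylbut-2-enyl)phenyl]-3-[4-methoxy-3-(methoxymethoxy)phenyl]prop-2-yn-1-one | COCOc1cc(C#CC(=O)c2c(OCOC)c(CC=C(C)C)c(OC)c(CC=C(C)C)c2OCOC)ccc1OC
F5 | step 7 | (E)-3-(diethylamino)-1-[4-methoxy-2,6-bis(methoxymethoxy)-3,5-bis(3-methylbut-2-enyl)phenyl]-3-[4-methoxy-3-(methoxymethoxy)phenyl]prop-2-en-1-one | CCN(CC)/C(c1ccc(OC)c(OCOC)c1)=C/C(=O)c1c(OCOC)c(CC=C(C)C)c(OC)c(CC=C(C)C)c1OCOC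
F6 | step 7 | 5-hydroxy-2-(3-hydroxy-4-methoxyphenyl)-7-methoxy-6,8-bis(3-methylbut-2-enyl)chromen-4-one | COc1ccc(-c2cc(=O)c3c(O)c(CC=C(C)C)c(OC)c(CC=C(C)C)c3o2)cc1O
F7 | step 4 | 3-methoxy-1,5-bis(methoxymethoxy)-2,4-bis(3-methylbut-2-enyl)benzene | COCOc1cc(OCOC)c(CC=C(C)C)c(OC)c1CC=C(C)C
F8 | step 4 | 2-iodo-5-methoxy-1,3-bis(methoxymethoxy)-4,6-bis(3-methylbut-2-enyl)benzene | COCOc1c(I)c(OCOC)c(CC=C(C)C)c(OC)c1CC=C(C)C
F9 | step 1 | methyl 2,6-dihydroxy-4-methoxybenzoate | COC(=O)c1c(O)cc(OC)cc1O
F10 | step 1 | methyl 4-methoxy-2,6-bis(prop-2-enyloxy)benzoate | COC(=O)c1c(OCC=C)cc(OC)cc1OCC=C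
F11 | step 1 | methyl 2,6-dihydroxy-4-methoxy-3,5-bis(prop-2-enyl)benzoate | COC(=O)c1c(O)c(CC=C)c(OC)c(CC=C)c1O
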